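Remark on the chemistry: the target is read as (2S,3R,5R)-3-bromo-5-[(2R)-2-bromo-1-chloropropan-2-yl]-2-[(E)-2-bromoethenyl]-2-methyloxolane (12). Its oxolane locants (O1, C2–C5; C1′ = CH2Cl, C2′ = exocyclic CBr) are used throughout, and starting enynol 1 is assumed to be bought as the pure (E)-isomer.

## The problem

- Target 12 is a C10H14Br3ClO oxolane with the carbon skeleton of a furanoid monoterpene. Two methyl-branched C4 units are joined through the ring methylene C4.
- There are four stereocentres: C2 (quaternary; O, CH3, (E)-bromovinyl), C3 (CHBr), C5 (CH–O) and the exocyclic C2′ (tertiary C–Br carrying CH3 and CH2Cl).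
- None of the halogens can be introduced safely by substitution. C3–Br sits beside a quaternary carbon, C2′–Br is tertiary with a defined configuration, and the Br(tertiary)/Cl(primary) pair is the reverse of what a BrCl addition to an isopropenyl group would give.
- The ring centres can control one another: C3–Br is cis to C2–CH3 and cis to the C5 side chain. C5/C2′ is an acyclic 1,2-relation and needs its own source.
- The feature that makes the key step possible is the array Br–C3–C2–O1–C5–C2′–Br. The ring oxygen O1 has a bromine two bonds away on each side, one on ring carbon C3 and one on the exocyclic C2′, each anti to its C–O bond. Read backwards, this is one molecule of Br2 added across a C2=C3 double bond and an oxirane made of O1, C5 and C2′.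
- Sensitive groups: the tertiary bromide β to oxygen (elimination, re-closure to an epoxide under base), the tertiary allylic ether at C2 (ionisation), and the bromovinyl group (Pd(0), Cr(II), organolithiums). The halogens should therefore arrive late and under non-basic, non-reducing conditions.

## Retrosynthesis

**12 ⇒ 9 + bromine.** The cuts are O1–C2, C3–Br and C2′–Br; the O1–C2′ bond of an oxirane is restored. The precursor is the epoxy bromodiene 9, (2S,3R)-3-[(2E,4E)-5-bromo-3-methylpenta-2,4-dien-1-yl]-2-(chloromethyl)-2-methyloxirane. This cut removes the ring, three of the four stereocentres and two of the three C–Br bonds at once. The neighbouring cuts (O1–C5/C2′–Br, or C–Br bonds singly) each remove one bond and leave a halohydrin to be made first. Precursor 9 has one stereogenic unit, a trans-configured trisubstituted oxirane, and no ring apart from it. The forward step must do four things: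
- attack the diene at its CH terminus;
- let the oxirane oxygen, not bromide, capture the cation;
- open the resulting epoxonium ion at C2′ with inversion;
- choose the alkene face that puts C3–Br cis to the C5 substituent.

**9 ⇒ 8 ⇒ 7.** The C1′–Cl bond is cut back to the primary alcohol 8, and the two C–O bonds of the oxirane back to the allylic alcohol 7, (2E,5E,7E)-8-bromo-2,6-dimethylocta-2,5,7-trien-1-ol. Keeping the C1′ oxygen until after epoxidation lets the hydroxyl group direct a Sharpless epoxidation. This picks the allylic alkene out of three and sets C5 and C2′ together. Precursor 7 is achiral. The forward steps need the (E)-geometry of the allylic alcohol (it becomes the C5/C2′ relative configuration) and a chloride substitution that leaves the oxirane closed.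

**7 ⇒ 4 + 6 (from 5).** The cut is the C3–C4 single bond of 7 (alkenyl carbon to allylic CH2), together with the C2–CH3 bond. This gives the bromodienyl chloride 4 and the alkenylalane 6, which comes from prop-2-yn-1-ol 5 by methylalumination. The cut is preferred to the one on the other side of the CH2 group because the alkenyl metal is then the simple, well-behaved one and the bromodiene travels as the electrophile. A skipped diene is also best made by alkenyl–allyl coupling, not by olefination of a β,γ-unsaturated aldehyde. The precursors have six and three carbons. The forward reaction must couple at the CH2 terminus with retention of both alkene geometries and leave the C–Br bond alone.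

**4 ⇒ 3 ⇒ 1.** The C–Cl bond of 4 is cut back to the alcohol 3, and the C–Br bond of 3 to the terminal alkyne of commercial (2E)-3-methylpent-2-en-4-yn-1-ol 1. Compound 1 already holds the methyl-branched (E)-alkene that becomes C2=C3 of 9. The forward reactions need an anti-Markovnikov, syn hydrometalation/bromination and an allylic substitution without transposition.

## Roads not taken

Alternative 1: the obvious, biomimetic cut is O1–C5 and C2′–Br. The tertiary alcohol A1, (1E,3S,4R,6E)-1,4-dibromo-8-chloro-3,7-dimethylocta-1,6-dien-3-ol, would be cyclised by 5-exo bromoetherification onto the trisubstituted alkene.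
- A1 already contains two of the four stereocentres as a tertiary-alcohol/secondary-bromide pair, which would have to be made enantioselectively first.
- The bromonium ion of a trisubstituted alkene is opened by a δ-hydroxyl at the CH carbon (oxolane) or at the tertiary carbon (oxane), and the CH2Cl group only partly biases this.
- A tertiary carbinol carrying CH3 and bromovinyl, two groups of similar size, gives little control over the C2/C5 relation.
- The step would form one C–Br bond and one stereo relation; the chosen step forms two C–Br bonds and three stereo relations from a precursor with a single stereogenic unit.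

Alternative 2: chiral pool. (3R)-Linalool A2 has all ten carbons and the correct configuration at the carbon that becomes C2. Allylic chlorination at the terminal (E)-methyl and bromoetherification would give the vinyl oxolane A3, (2R,5R)-5-[(2R)-2-bromo-1-chloropropan-2-yl]-2-ethenyl-2-methyloxolane.
- A3 has no handle for bromination of the ring methylene C3, an unactivated CH2 beside a quaternary carbon.
- Converting vinyl to (E)-2-bromovinyl needs oxidative cleavage and a Cr(II) olefination in the presence of a tertiary bromide.
- The cyclisation of A2-type alcohols gives both C5 epimers.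
- The one stereocentre bought from the pool is one the chosen plan sets without extra steps.

Alternative 3: cut C2′–Br and C1′–Cl, i.e. late bromochlorination of the isopropenyl oxolane A4, (2S,3R,5R)-3-bromo-2-[(E)-2-bromoethenyl]-2-methyl-5-(prop-1-en-2-yl)oxolane.
- Chloride opens the bromonium ion of a 1,1-disubstituted alkene at the tertiary carbon. This gives Cl(tertiary)/Br(primary), the constitutional isomer of what is needed.
- There is no free allylic hydroxyl to direct halide delivery, and the isopropenyl group rotates freely, so face selectivity is weak.
- A4 still needs all three ring stereocentres, so nothing is saved upstream.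

Key step: step 6

## Route

Step 1
Reactants: 1 (2E)-3-methylpent-2-en-4-yn-1-ol
Product: 3 (2E,4E)-5-bromo-3-methylpenta-2,4-dien-1-ol, via bis-zirconated dienyl alkoxide 2 (not isolated)
Conditions: Cp2Zr(H)Cl (2.2 equiv), THF, 0 °C → rt; then NBS (1.05 equiv), 0 °C
Reagents that add atoms: N-bromosuccinimide, O=C1CCC(=O)N1Br
Why: Hydrozirconation with the Schwartz reagent is syn and places Zr on the terminal alkyne carbon of the 1,3-enyne; the first equivalent is consumed by the hydroxyl group as a zirconium alkoxide. Bromination of the C–Zr bond with NBS goes with retention and should give the (E)-bromide; the existing (E)-trisubstituted alkene is untouched.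

Step 2
Reactants: 3 (2E,4E)-5-bromo-3-methylpenta-2,4-dien-1-ol
Product: 4 (1E,3E)-1-bromo-5-chloro-3-methylpenta-1,3-diene
Conditions: NCS, Me2S, CH2Cl2, −30 → 0 °C
Reagents that add atoms: N-chlorosuccinimide, O=C1CCC(=O)N1Cl
Why: Corey–Kim chlorination converts a primary allylic alcohol into the chloride by SN2 displacement of an alkoxysulfonium ion under neutral conditions, without allylic transposition or change of alkene geometry. The chloride would be used crude.

Step 3
Reactants: 5 prop-2-yn-1-ol; 4 (1E,3E)-1-bromo-5-chloro-3-methylpenta-1,3-diene
Product: 7 (2E,5E,7E)-8-bromo-2,6-dimethylocta-2,5,7-trien-1-ol, via alkenylalane 6 (not isolated)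
Conditions: 5, Me3Al (3 equiv), Cp2ZrCl2 (25 mol %), CH2Cl2, 0 °C → rt; then 4, Pd(PPh3)4 (5 mol %), THF, 0 °C, no zinc salt; aq. Rochelle salt
Reagents that add atoms: trimethylaluminium, C[Al](C)C
Why: Negishi zirconium-catalysed methylalumination of the O-aluminated propargyl alcohol is syn, with CH3 on the internal carbon, and fixes the (2E)-alkene. Palladium-catalysed alkenyl–allyl coupling (Negishi) joins the alane to the CH2 terminus of the π-allyl complex from 4 with retention of both geometries. The allylic C–Cl bond should undergo oxidative addition far faster than the dienyl C–Br bond, and alkenylalanes couple only slowly with alkenyl halides when no zinc salt is present.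

Step 4
Reactants: 7 (2E,5E,7E)-8-bromo-2,6-dimethylocta-2,5,7-trien-1-ol
Product: 8 [(2R,3R)-3-[(2E,4E)-5-bromo-3-methylpenta-2,4-dien-1-yl]-2-methyloxiran-2-yl]methanol
Conditions: Ti(OiPr)4 (10 mol %), D-(−)-diethyl tartrate (12 mol %), t-BuOOH, 4 Å MS, CH2Cl2, −20 °C
Reagents that add atoms: tert-butyl hydroperoxide, CC(C)(C)OO
Why: Sharpless asymmetric epoxidation reacts only at the alkene of the allylic alcohol. D-(−)-tartrate gives the (2R,3R)-epoxy alcohol from an (E)-2-methylalk-2-en-1-ol (L-(+)-tartrate gives the (2S,3S) series, as with geraniol). Both C5 and the precursor of C2′ are set here, and the bromodiene is inert.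

Step 5
Reactants: 8 [(2R,3R)-3-[(2E,4E)-5-bromo-3-methylpenta-2,4-dien-1-yl]-2-methyloxiran-2-yl]methanol
Product: 9 (2S,3R)-3-[(2E,4E)-5-bromo-3-methylpenta-2,4-dien-1-yl]-2-(chloromethyl)-2-methyloxirane
Conditions: PPh3, CCl4, NaHCO3, 65 °C
Reagents that add atoms: tetrachloromethane, ClC(Cl)(Cl)Cl
Why: Appel reaction: chloride displaces the oxyphosphonium group at the primary carbon, a standard conversion of 2,3-epoxy alcohols into epoxy chlorides. No stereocentre is touched; the descriptor at the oxirane carbon changes from R to S only because CH2Cl outranks the ring carbon.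

Step 6
Reactants: 9 (2S,3R)-3-[(2E,4E)-5-bromo-3-methylpenta-2,4-dien-1-yl]-2-(chloromethyl)-2-methyloxirane
Product: 12 (2S,3R,5R)-3-bromo-5-[(2R)-2-bromo-1-chloropropan-2-yl]-2-[(E)-2-bromoethenyl]-2-methyloxolane, via bromonium ion 10 (not isolated), via bicyclic epoxonium bromide 11 (not isolated)
Conditions: Br2 (1.0 equiv, slow addition), CH2Cl2, −78 °C, dark
Reagents that add atoms: bromine, BrBr
Why: Proposed new method: bromine attacks the trisubstituted alkene of the bromodiene at its CH terminus (the bromovinyl alkene is deactivated) to give the unsymmetrical bromonium ion 10 with the charge on the tertiary allylic carbon; the oxirane oxygen, two atoms away, captures this carbon in a 5-endo closure to the 1-oxoniabicyclo[3.1.0]hexane 11, and bromide then opens 11 by SN2 at the exocyclic tertiary carbon, so the oxolane is the ring that is closed and the oxirane is the ring that is opened. The closest known reaction types are bromonium-initiated epoxide-opening cascades and transannular epoxide participation in alkene bromination (epoxonium formation followed by halide capture), and the 5-endo halocyclisation of (E)-homoallylic alcohols; new here is an oxirane as the 5-endo nucleophile toward a diene-derived bromonium ion with bromide as the terminating nucleophile. C2 and C3 are set by anti addition of O and Br across the (E)-alkene, which places C3–Br cis to C2–CH3 and trans to the bromovinyl group. C2′ is set by inversion at the oxirane carbon, which turns the (S)-oxirane carbon of 9 into the (R)-bromide, while C5 keeps the configuration from step 4. The C3/C5 relation rests on the transition-state shape: anti opening of the bromonium ion needs a pseudo-equatorial C3–Br in the forming ring, and the oxirane methyl group that points over this ring (cis to the tether because 7 was an (E)-allylic alcohol) disfavours the boat-like bicyclic arrangement, so the chair-like one, in which this bromine is cis to the oxirane bridge, should be preferred; this is the same 3,5-cis outcome as in the homoallylic alcohol series. The step needs capture by oxygen before capture by bromide (intramolecular five-membered closure, low temperature, no added bromide) and opening at C2′ and not at C5 (tertiary against secondary, partly offset by the CH2Cl group). Any bromohydrin formed from 9 by adventitious HBr should cyclise to the same product, so both paths converge, and both bromine atoms of the reagent end up in 12.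

## Compound list

1 | (2E)-3-methylpent-2-en-4-yn-1-ol | C#C/C(C)=C/CO | starting material
2 | (2E,4E)-3-methylpenta-2,4-dien-1-ol carrying chlorobis(cyclopentadienyl)zirconium on O and on C5 | Cl[Zr](C1C=CC=C1)(C1C=CC=C1)/C=C/C(C)=C/CO[Zr](Cl)(C1C=CC=C1)C1C=CC=C1 | intermediate
3 | (2E,4E)-5-bromo-3-methylpenta-2,4-dien-1-ol | OC/C=C(C)/C=C/Br | intermediate
4 | (1E,3E)-1-bromo-5-chloro-3-methylpenta-1,3-diene | ClC/C=C(C)/C=C/Br | intermediate
5 | prop-2-yn-1-ol | C#CCO | starting material
6 | [(1E)-3-[(dimethylalumanyl)oxy]-2-methylprop-1-en-1-yl]dimethylalumane | C[Al](C)/C=C(\C)CO[Al](C)C | intermediate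
7 | (2E,5E,7E)-8-bromo-2,6-dimethylocta-2,5,7-trien-1-ol | OC/C(C)=C/C/C=C(C)/C=C/Br | intermediate
8 | [(2R,3R)-3-[(2E,4E)-5-bromo-3-methylpenta-2,4-dien-1-yl]-2-methyloxiran-2-yl]methanol | C[C@]1(CO)O[C@@H]1C/C=C(C)/C=C/Br | intermediate
9 | (2S,3R)-3-[(2E,4E)-5-bromo-3-methylpenta-2,4-dien-1-yl]-2-(chloromethyl)-2-methyloxirane | C[C@]1(CCl)O[C@@H]1C/C=C(C)/C=C/Br | intermediate
10 | bromonium bromide of 9: Br+ bridges the CH and C(CH3) carbons of the former trisubstituted alkene, on the face anti to the later C–O bond | C[C@]1(CCl)O[C@@H]1C[C@H]2[Br+][C@]2(C)/C=C/Br.[Br-] | intermediate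
11 | 3-bromo-2-[(E)-2-bromoethenyl]-6-(chloromethyl)-2,6-dimethyl-1-oxoniabicyclo[3.1.0]hexane bromide; 3-Br cis to 2-CH3 and to the C6 bridge, 6-CH3 endo | C[C@@]1(CCl)[C@H]2C[C@@H](Br)[C@](C)(/C=C/Br)[O+]12.[Br-] | intermediate
12 | (2S,3R,5R)-3-bromo-5-[(2R)-2-bromo-1-chloropropan-2-yl]-2-[(E)-2-bromoethenyl]-2-methyloxolane | C[C@](Br)(CCl)[C@H]1C[C@@H](Br)[C@](C)(/C=C/Br)O1 | target

## Step count and risks

Total: 6 steps. Longest linear sequence: 6 steps (1 → 3 → 4 → 7 → 8 → 9 → 12); prop-2-yn-1-ol 5 enters in step 3 without steps of its own.

**Step 6 (key step, proposed new method).** Three things may go wrong.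
- Poor π-facial selectivity in the ring closure. The controlling centre is tied into the oxirane, and the conformational argument is not proven for an epoxide nucleophile.
- Capture of the allyl-type cation by bromide before the oxirane oxygen reaches it, which would be plain dibromination of the diene.
- Opening of the epoxonium ion at C5 instead of C2′, giving ring expansion to an oxane, because the CH2Cl group lowers the cationic character of the tertiary carbon.

Fallback, known chemistry, from 9 back to 12: 9 would be opened with HBr (48 % aq. HBr, Et2O, −20 °C; attack at the tertiary carbon with inversion) to the bromohydrin (2R,3R,5E,7E)-2,8-dibromo-1-chloro-2,6-dimethylocta-5,7-dien-3-ol F1. F1 would then be cyclised with NBS in MeCN at 0 °C. This is a 5-endo bromoetherification of a homoallylic alcohol, for which the halogen ends up cis to the carbinol substituent, and it gives 12.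

**Step 3.** Oxidative addition of Pd(0) into the dienyl C–Br bond of 4 or of product 7 may compete, as may methyl transfer from aluminium. Ionisation of the pentadienyl chloride by the Lewis-acidic alane may also scramble the alkene geometry.

Fallback, from 5 (through the same alane 6) back to 7, with bromine introduced after the coupling:
- Commercial 2-methyl-2-vinyloxirane would be opened in the 1,4-sense with chloride (conc. HCl, cat. CuCl, 0 °C) to (2E)-4-chloro-2-methylbut-2-en-1-ol F2.
- F2 would be silylated (TBSCl, imidazole) to tert-butyl{[(2E)-4-chloro-2-methylbut-2-en-1-yl]oxy}dimethylsilane F3.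
- Alane 6 would be coupled with F3 (Pd(PPh3)4, THF) to (2E,5E)-7-{[tert-butyl(dimethyl)silyl]oxy}-2,6-dimethylhepta-2,5-dien-1-ol F4.
- MnO2 would give the enal (2E,5E)-7-{[tert-butyl(dimethyl)silyl]oxy}-2,6-dimethylhepta-2,5-dienal F5.
- Takai olefination (CHBr3, CrBr2, THF, 0 °C) would give the silyl ether {[(2E,5E,7E)-8-bromo-2,6-dimethylocta-2,5,7-trien-1-yl]oxy}(tert-butyl)dimethylsilane F6.
- Bu4NF would release 7.

**Step 1.** Hydrozirconation in the presence of the free hydroxyl group may stay incomplete, and surplus hydride or NBS may over-reduce or over-brominate the diene.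

Fallback, from 1 back to 3: palladium-catalysed hydrostannation (Bu3SnH, PdCl2(PPh3)2, THF, 0 °C) would give (2E,4E)-3-methyl-5-(tributylstannyl)penta-2,4-dien-1-ol F7. Bromodestannylation with NBS (CH2Cl2, 0 °C, retention) would give 3.

**Step 5.** Chloride or traces of HCl may open the oxirane at 65 °C, or the epoxy alcohol may rearrange before substitution.

Fallback, from 8 back to 9: 8 would be converted at −20 °C (MsCl, Et3N, CH2Cl2) into the isolated sulfonate [(2R,3R)-3-[(2E,4E)-5-bromo-3-methylpenta-2,4-dien-1-yl]-2-methyloxiran-2-yl]methyl methanesulfonate F8. F8 would be displaced with LiCl in DMF at room temperature to give 9.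

## Further compounds

F1 | step 6 | (2R,3R,5E,7E)-2,8-dibromo-1-chloro-2,6-dimethylocta-5,7-dien-3-ol | C[C@](Br)(CCl)[C@H](O)C/C=C(C)/C=C/Br
F2 | step 3 | (2E)-4-chloro-2-methylbut-2-en-1-ol | OC/C(C)=C/CCl
F3 | step 3 | tert-butyl{[(2E)-4-chloro-2-methylbut-2-en-1-yl]oxy}dimethylsilane | CC(C)(C)[Si](C)(C)OC/C(C)=C/CCl
F4 | step 3 | (2E,5E)-7-{[tert-butyl(dimethyl)silyl]oxy}-2,6-dimethylhepta-2,5-dien-1-ol | OC/C(C)=C/C/C=C(C)/CO[Si](C)(C)C(C)(C)C
F5 | step 3 | (2E,5E)-7-{[tert-butyl(dimethyl)silyl]oxy}-2,6-dimethylhepta-2,5-dienal | O=C/C(C)=C/C/C=C(C)/CO[Si](C)(C)C(C)(C)C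
F6 | step 3 | {[(2E,5E,7E)-8-bromo-2,6-dimethylocta-2,5,7-trien-1-yl]oxy}(tert-butyl)dimethylsilane | CC(C)(C)[Si](C)(C)OC/C(C)=C/C/C=C(C)/C=C/Br
F7 | step 1 | (2E,4E)-3-methyl-5-(tributylstannyl)penta-2,4-dien-1-ol | CCCC[Sn](CCCC)(CCCC)/C=C/C(C)=C/CO
F8 | step 5 | [(2R,3R)-3-[(2E,4E)-5-bromo-3-methylpenta-2,4-dien-1-yl]-2-methyloxiran-2-yl]methyl methanesulfonate | C[C@]1(COS(C)(=O)=O)O[C@@H]1C/C=C(C)/C=C/Br
A1 | alternative 1 | (1E,3S,4R,6E)-1,4-dibromo-8-chloro-3,7-dimethylocta-1,6-dien-3-ol | ClC/C(C)=C/C[C@@H](Br)[C@@](C)(O)/C=C/Br
A2 | alternative 2 | (3R)-3,7-dimethylocta-1,6-dien-3-ol ((R)-linalool) | C=C[C@@](O)(C)CCC=C(C)C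
A3 | alternative 2 | (2R,5R)-5-[(2R)-2-bromo-1-chloropropan-2-yl]-2-ethenyl-2-methyloxolane | C[C@](Br)(CCl)[C@H]1CC[C@](C)(C=C)O1
A4 | alternative 3 | (2S,3R,5R)-3-bromo-2-[(E)-2-bromoethenyl]-2-methyl-5-(prop-1-en-2-yl)oxolane | CC(=C)[C@H]1C[C@@H](Br)[C@](C)(/C=C/Br)O1
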